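The compounds are numbered 1–23 in the order they appear in the steps. Eudesmane numbering is used throughout: ring A is C1–C5 plus C10, ring B is C5–C10, C14 is the methyl on C10, C15 the carbon on C4, C11 the side-chain carbon on C7, C12 its carboxyl carbon and C13 its methylene carbon. β is the face that carries C14.

## Analysis of the target

The target 23 is a eudesmane, a trans-fused decalin, in which the usual 8,12-lactone is opened to a C12 methyl ester and an 8β-acetate. It has five stereocentres: C3 (β-isobutyrate, equatorial), C5 (α-hydroperoxide), C7 (β acrylate arm, equatorial), C8 (β-acetate, axial) and C10 (β-methyl, quaternary). The C5 oxygen is trans to C14, the C7 and C8 substituents are cis to each other, and the C8 acetate is 1,3-diaxial to C14. The sensitive groups are the tertiary allylic hydroperoxide (reduction, base, acid-induced cleavage), the 2-substituted acrylate (conjugate addition, hydrogenation) and three different esters; a free 8β-hydroxyl next to the C12 ester would close back to the lactone. The hard points are the absolute configuration of quaternary C10, the hindered axial oxygen at C8, the order in which the three esters are made, and a hydroperoxide that tolerates almost no later chemistry. The hydroperoxide and the C4=C15 methylene together are the ene product of a C4=C5 alkene, so C5 needs no control until the last step and C10 is the only centre that must be set early. The strategy rests on C10: it is shared by both rings, carries C14, and sits 1,3 to the C8 oxygen in ring B, while ring A has oxygen at C3 and carbon on C4. That is the pattern left when a 2-oxygenated butadiene (C6–C7=C8–C9) adds across the methyl-bearing alkene (C5=C10) of a methoxy-methyl-benzoquinone.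

## Retrosynthetic reasoning

**C5–O and the C4=C15 alkene.** The hydroperoxide of 23 is removed first, back to the tetrasubstituted C4=C5 alkene of 22. This is the only disconnection that makes C5 and the exocyclic methylene in one operation, and it puts the least stable group at the very end. The forward step must attack C5 from the α face and take its hydrogen from C15.

**The acetate and methyl ester.** The 8β-acetate and the C12 methyl ester of 22 are read as an opened cis-lactone, 19, through hydroxy ester 21. The lactone ties O8 to C12 while C13 is installed, so no other enolisable ester is present at that stage. The forward steps must open the lactone without touching the isobutyrate and cap the 8β-hydroxyl before it closes again.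

**The isobutyrate and C13.** Removing the isobutyrate gives 18, and cutting C11=C13 gives hydroxy lactone 15. The lactone α-carbon is the only acidic carbon in 15, which makes a Mannich-type methylenation clean.

**C3–H, C8–H and the lactone C–O bond.** The 3β-alcohol of 15 comes from enone 14, and the lactone of 14 from keto ester 12 by reduction of the C8 ketone. Both hydride additions are steered by C14: the C8 ketone is 1,3 to the axial methyl, so the hydride comes from the α face and the new oxygen is axial and cis to the C7 arm.

**C7–C11.** The acetate arm of 12 is cut at C7–C11, back to silyl enol ether 9. The C7=C8 position of that enol ether is fixed by the cycloaddition, so the two-carbon unit goes to C7 and not C9, and it can be delivered without base in the presence of the ring-A enone. C7 is then α to a ketone and is set by equilibration.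

**Ring A oxidation pattern.** Enone 9 comes from dienone 8 by saturating C1=C2, and 8 from the vinylogous ester 6 by carbonyl reduction and transposition. This removes O1, moves the carbonyl to C3 and keeps C4=C5.

**C4–C15.** The methyl of 6 is attached through enol triflate 5, made from the C4 ketone of adduct 4. C5–H is the only acidic hydrogen of 4, so the triflate fixes the C4=C5 alkene without a separate dehydration, and the methyl arrives by cross-coupling rather than by carbonyl addition.

**C9–C10 and C5–C6.** Adduct 4 is cut into quinone 3 and diene 2. These two bonds close ring B, set C10, place oxygen at C8 and leave ring A with the C3 oxygen and the C4 carbonyl. Diene 2 comes from 1 in one step, and 3 is commercial.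

## Alternatives that were turned down

**Alternative 1:** The C7–C11 bond is cut and the two carbons are delivered from O8 through a mixed bromoacetal, A1, on an 8β-hydroxy-4,6-diene. In the forward key step Bu3SnH and AIBN generate the C11 radical, which adds 5-exo to C7 and gives the cis-fused lactol ether A2. In its favour, the tether enforces the cis relation of C7 and C8, and no enolate chemistry is needed. On that point it is stronger than the chosen route, which relies on equilibration at C7 and on hydride facial selectivity at C8. Against it, the step does not make ring B or C10; an enantiopure decalin dienol has to be built first by a separate asymmetric annulation. The radical also adds to a conjugated diene, so the intermediate is an allylic radical spread over C6 and C4, and hydrogen delivery at C4 would move the alkene out of C4=C5. A2 still needs oxidation to the lactone, methylenation and the same lactone opening, so the end game is not shortened. The chosen strategy instead builds ring B, C10 and O8 catalytically from two simple components.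

**Alternative 2:** The C5–C10 bond is cut across the decalin, leading back to a ten-membered enone lactone, A3, with an exocyclic C10=C14 alkene. In the forward key step Fe(acac)3 and PhSiH3 transfer a hydrogen atom to C14, and the C10 radical adds across the ring to C5 to give the 3-keto eudesmanolide A4. In its favour, one mild step closes both rings and makes the quaternary centre, and the lactone with C7 and C8 is in place before cyclisation; that last point is stronger than in the chosen route. Against it, an enantiopure ten-membered ring with a cis-lactone is itself a long synthesis. The ring-fusion outcome depends on the conformer population of the macrocycle. A4 arrives with C4 as a saturated methine and C11 as a saturated methyl, so both alkenes of the target must be rebuilt, and the hydrogen-atom-transfer conditions would not tolerate the acrylate. The chosen strategy offers a bimolecular, catalyst-controlled bond formation from commercial inputs and a shorter sequence.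

**Alternative 3:** The C1–C10 bond is cut and a temporary C3–C8 bond added, giving the bicyclo[2.2.2]octene vinyl carbinol A5, made from a masked o-benzoquinone and an acrylate. In the forward key step KH and 18-crown-6 form the alkoxide, which undergoes an anionic oxy-Cope shift to the cis-decalin A6. In its favour, C10 is made stereospecifically, and C7 is fixed relative to C10. A6 also already has the C3 ketone with C1 and C2 as methylenes, so the transposition and hydrogenation of the chosen route are not needed; on ring A it is stronger. Against it, the cycloaddition that makes A5 is racemic unless an auxiliary is added. The C7 substituent of A6 is a carboxyl carbon directly on the ring; it would have to become C11, an sp2 carbon carrying C12 and C13, which means adding two carbons at an acyl carbon. The C4 ketal must also be converted into the methyl-bearing alkene, and the enol ether points to C9, not C7. The chosen strategy gives absolute control at C10 and brings the side chain in at the correct oxidation level.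

Key step: step 2

Assumption: the sense of induction in step 2 is assigned from the two-point binding model of the oxazaborolidinium ion (B–O bond and C5–H···O contact), which points to the (S)-configured catalyst; if the model misleads, the mirror-image catalyst is used and nothing else changes.

## Route

**Step 1**
Reactants: 1 methyl vinyl ketone
Product: 2 2-(tert-butyldimethylsilyloxy)buta-1,3-diene
Conditions: TBSOTf, Et3N, Et2O, 0 °C to rt
Reagents that add atoms: tert-butyldimethylsilyl triflate, CC(C)(C)[Si](C)(C)OS(=O)(=O)C(F)(F)F
Why: Soft enolisation (silyl dienol ether formation): the triflate silylates the carbonyl oxygen and the amine removes a methyl proton; only the methyl group has α-hydrogens.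

**Step 2**
Reactants: 3 2-methoxy-5-methyl-1,4-benzoquinone; 2 2-(tert-butyldimethylsilyloxy)buta-1,3-diene
Product: 4 cis-fused adduct 3-methoxy-8-(tert-butyldimethylsilyloxy)-11,12,13,15-tetranor-5β-eudesma-2,7-diene-1,4-dione (5β-H and 10β-CH3)
Conditions: (S)-o-tolyl-diphenylprolinol oxazaborolidinium triflimide, [C24H25BNO][N(SO2CF3)2] (20 mol %), CH2Cl2, −78 to −40 °C
Reagents that add atoms: none
Why: The cation binds the C4 carbonyl oxygen of 3 on the lone pair syn to C5–H, with a C5–H···O contact to the ring oxygen as second anchor; this activates the C5=C10 alkene and makes C10, β to C4=O, its most electrophilic carbon. The diene then adds in a concerted, asynchronous, suprafacial Diels–Alder reaction, the more nucleophilic terminus C9 bonding to C10 and C6 to C5; the closest known reaction type is the chiral-cation-catalysed addition of 2-siloxydienes to substituted 1,4-benzoquinones. Ring B is closed as a six-membered ring in this one intermolecular [4+2] event, both σ-bonds coming from a single six-electron transition state, not from a stepwise exo or endo closure. C10 and C5 are created together: their cis relation follows from suprafacial addition to the ring alkene, and their absolute configuration from the phenyl group of the catalyst, which covers one face of the bound quinone. The step needs site selectivity, regioselectivity and one enantioface. The methoxy group turns C2=C3 into a vinylogous ester and takes it out of play. The uncatalysed polarisation (C4=O is the stronger acceptor because C1=O is the vinylogous ester carbonyl) and the catalyst's need for a flanking C–H on the reacting alkene both send C9 to C10. Only C10 must survive; C5 is erased in step 3.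

**Step 3**
Reactants: 4 cis-fused adduct
Product: 5 3-methoxy-1-oxo-8-(tert-butyldimethylsilyloxy)-11,12,13,15-tetranoreudesma-2,4,7-trien-4-yl triflate
Conditions: KN(SiMe3)2, THF, −78 °C; PhNTf2, −78 to 0 °C
Reagents that add atoms: N-phenyl-bis(trifluoromethanesulfonimide), O=S(=O)(N(c1ccccc1)S(=O)(=O)C(F)(F)F)C(F)(F)F
Why: C5–H is the only acidic hydrogen of 4 (C10 is quaternary, C2 and C3 are sp2), so the C4 enolate forms regiospecifically and is triflated on oxygen (enol triflate formation); this fixes the C4=C5 alkene and leaves C10 as the only stereocentre.

**Step 4**
Reactants: 5 C4 enol triflate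
Product: 6 3-methoxy-8-(tert-butyldimethylsilyloxy)-11,12,13-trinoreudesma-2,4,7-trien-1-one
Conditions: MeZnCl (2 equiv), Pd(PPh3)4 (5 mol %), THF, 0 °C to rt
Reagents that add atoms: methylzinc chloride, C[Zn]Cl
Why: Negishi coupling: oxidative addition of the electron-poor dienyl triflate to zerovalent palladium, transmetallation from zinc and reductive elimination put C15 on C4; the organozinc reagent does not add to the dienone carbonyl or disturb the silyl enol ether.

**Step 5**
Reactants: 6 methoxy dienone
Product: 8 8-(tert-butyldimethylsilyloxy)-11,12,13-trinoreudesma-1,4,7-trien-3-one, via C1 allylic alcohol 7 (not isolated)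
Conditions: i-Bu2AlH (1.2 equiv), CH2Cl2, −78 °C; aq. KNaC4H4O6; then PPTS (5 mol %), acetone–H2O, 0 °C
Reagents that add atoms: water, O
Why: Stork–Danheiser transposition: 1,2-hydride addition to the vinylogous ester carbonyl gives 7, whose hydroxyl ionises under very mild acid to a cation stabilised by the methoxy group and the C4=C5 alkene; water adds at C3 and methanol leaves, which removes O1 and gives the C3 ketone with C1=C2. The silyl enol ether hydrolyses only by slower C-protonation and should survive buffered acid at 0 °C.

**Step 6**
Reactants: 8 cross-conjugated dienone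
Product: 9 8-(tert-butyldimethylsilyloxy)-11,12,13-trinoreudesma-4,7-dien-3-one
Conditions: H2 (1 atm), RhCl(PPh3)3 (5 mol %), benzene, rt
Reagents that add atoms: none
Why: Homogeneous hydrogenation with this rhodium complex reduces the disubstituted C1=C2 alkene of a 1,4-dien-3-one and leaves the tetrasubstituted C4=C5 alkene and the trisubstituted silyl enol ether alone (known site selectivity for steroidal and sesquiterpenoid dienones).

**Step 7**
Reactants: 9 enone silyl enol ether
Product: 12 ethyl 3,8-dioxo-13-noreudesm-4-en-12-oate (7β arm), via siloxycyclopropane ester 10 (not isolated), via 7α-epimeric keto ester 11 (not isolated)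
Conditions: N2CHCO2Et (slow addition), Rh2(OAc)4 (1 mol %), CH2Cl2, rt; Bu4NF, AcOH, THF, 0 °C; DBU (0.2 equiv), THF, rt
Reagents that add atoms: ethyl diazoacetate, CCOC(=O)C=[N+]=[N-]
Why: The rhodium carbenoid cyclopropanates the electron-rich silyl enol ether, not the electron-poor enone, and so forms C7–C11 regiospecifically; fluoride then opens the donor–acceptor cyclopropane at C8–C11 to the γ-keto ester (siloxycyclopropane route to 1,4-dicarbonyl compounds). C7 is now α to the C8 ketone and is equilibrated by DBU to the equatorial 7β epimer in the chair of ring B that keeps C14 axial.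

**Step 8**
Reactants: 12 keto ester
Product: 14 3-oxo-13-noreudesm-4-en-12,8β-olide, via 8β-hydroxy ester 13 (not isolated)
Conditions: LiBH(s-Bu)3 (1.05 equiv), THF, −78 to 0 °C; H2O; TsOH (cat.), CH2Cl2, rt
Reagents that add atoms: none
Why: The bulky hydride attacks the C8 ketone equatorially, from the α face opposite the 1,3-diaxial C14 methyl, giving the axial 8β-alkoxide; this is cis to the C7 arm and closes the γ-lactone (reduction–lactonisation). The hindered β,β-disubstituted enone should react much more slowly at −78 °C.

**Step 9**
Reactants: 14 keto lactone
Product: 15 3β-hydroxy-13-noreudesm-4-en-12,8β-olide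
Conditions: NaBH4, CeCl3·7H2O, MeOH, −20 °C
Reagents that add atoms: none
Why: Luche reduction: 1,2-hydride delivery to the enone carbonyl along the axial trajectory from the α face gives the equatorial 3β-allylic alcohol, as with steroidal 4-en-3-ones; the lactone is not reduced.

**Step 10**
Reactants: 15 hydroxy lactone
Product: 18 3β-hydroxyeudesma-4,11(13)-dien-12,8β-olide, via Mannich base 16 (not isolated), via trimethylammonium iodide 17 (not isolated)
Conditions: LiN(i-Pr)2 (2.3 equiv), THF, −78 °C; [Me2N=CH2]I, −78 to 0 °C; MeI, MeOH, rt; aq. NaHCO3, EtOAc
Reagents that add atoms: N,N-dimethylmethyleneiminium iodide, C=[N+](C)C.[I-]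
Why: Two equivalents of base give the alkoxide and the lactone enolate; Mannich reaction of the enolate with the iminium salt gives 16, and N-methylation followed by β-elimination of trimethylamine gives the α-methylene lactone (standard α-methylenation). The C11 stereocentre of 16 is erased.

**Step 11**
Reactants: 18 hydroxy methylene lactone
Product: 19 3β-isobutyryloxyeudesma-4,11(13)-dien-12,8β-olide
Conditions: i-PrCOCl, pyridine, DMAP (cat.), CH2Cl2, 0 °C
Reagents that add atoms: isobutyryl chloride, CC(C)C(=O)Cl
Why: Acylation of the only free hydroxyl, a secondary allylic alcohol, with an acid chloride under nucleophilic catalysis; C3 is not touched.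

**Step 12**
Reactants: 19 isobutyrate lactone
Product: 21 methyl 8β-hydroxy-3β-isobutyryloxyeudesma-4,11(13)-dien-12-oate, via lithium carboxylate 20 (not isolated)
Conditions: LiOH (1.1 equiv), THF–H2O, 0 °C; evaporate; MeI, DMF, rt
Reagents that add atoms: lithium hydroxide, [Li+].[OH-]; iodomethane, CI
Why: Hydroxide should open the strained, conjugated γ-lactone at the acyl carbon much faster than it attacks the hindered secondary isobutyrate, and SN2 alkylation of the carboxylate with iodomethane gives the methyl ester under conditions too mild for relactonisation. C8 keeps its configuration because the C8–O bond is not broken.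

**Step 13**
Reactants: 21 hydroxy methyl ester (used crude)
Product: 22 methyl 8β-acetoxy-3β-isobutyryloxyeudesma-4,11(13)-dien-12-oate
Conditions: Ac2O, Et3N, DMAP (cat.), CH2Cl2, 0 °C to rt
Reagents that add atoms: acetic anhydride, CC(=O)OC(C)=O
Why: DMAP-catalysed acetylation of the hindered axial 8β-hydroxyl; once capped, the hydroxyl can no longer close back onto C12.

**Step 14**
Reactants: 22 diene triester
Product: 23 methyl 8β-acetoxy-5α-hydroperoxy-3β-isobutyryloxyeudesma-4(15),11(13)-dien-12-oate (target, CNP0244758.1)
Conditions: O2, tetraphenylporphyrin (cat.), visible light, CH2Cl2, −20 °C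
Reagents that add atoms: dioxygen, O=O
Why: Schenck ene reaction: singlet oxygen attacks the electron-rich tetrasubstituted C4=C5 alkene (the acrylate is inert) from the α face, opposite the axial C14 methyl, bonds to C5 and takes a hydrogen from C15, so the alkene moves to C4=C15 and the 5α-hydroperoxide, trans to C14, results. The aligned hydrogen on C3 is deactivated by the geminal acyloxy group, and the α-hydrogen on C6 is equatorial and not aligned.

## Compound list

1 | methyl vinyl ketone | CC(=O)C=C | starting material
2 | 2-(tert-butyldimethylsilyloxy)buta-1,3-diene | C=CC(=C)O[Si](C)(C)C(C)(C)C | intermediate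
3 | 2-methoxy-5-methyl-1,4-benzoquinone | COC1=CC(=O)C(C)=CC1=O | starting material
4 | cis-fused adduct, 3-methoxy-8-(tert-butyldimethylsilyloxy)-11,12,13,15-tetranor-5β-eudesma-2,7-diene-1,4-dione | C1[C@@H]2C(=O)C(OC)=CC(=O)[C@]2(C)CC(O[Si](C)(C)C(C)(C)C)=C1 | intermediate
5 | 3-methoxy-1-oxo-8-(tert-butyldimethylsilyloxy)-11,12,13,15-tetranoreudesma-2,4,7-trien-4-yl triflate | C1C2=C(OS(=O)(=O)C(F)(F)F)C(OC)=CC(=O)[C@]2(C)CC(O[Si](C)(C)C(C)(C)C)=C1 | intermediate
6 | 3-methoxy-8-(tert-butyldimethylsilyloxy)-11,12,13-trinoreudesma-2,4,7-trien-1-one | C1C2=C(C)C(OC)=CC(=O)[C@]2(C)CC(O[Si](C)(C)C(C)(C)C)=C1 | intermediate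
7 | 3-methoxy-8-(tert-butyldimethylsilyloxy)-11,12,13-trinoreudesma-2,4,7-trien-1-ol (C1 epimers, not isolated) | C1C2=C(C)C(OC)=CC(O)[C@]2(C)CC(O[Si](C)(C)C(C)(C)C)=C1 | intermediate
8 | 8-(tert-butyldimethylsilyloxy)-11,12,13-trinoreudesma-1,4,7-trien-3-one | C1C2=C(C)C(=O)C=C[C@]2(C)CC(O[Si](C)(C)C(C)(C)C)=C1 | intermediate
9 | 8-(tert-butyldimethylsilyloxy)-11,12,13-trinoreudesma-4,7-dien-3-one | C1C2=C(C)C(=O)CC[C@]2(C)CC(O[Si](C)(C)C(C)(C)C)=C1 | intermediate
10 | siloxycyclopropane ester, C11 (bearing CO2Et) bridging C7 and C8, 8-OTBS (cyclopropane diastereomers, not isolated) | CCOC(=O)C1C2CC3=C(C)C(=O)CC[C@]3(C)CC12O[Si](C)(C)C(C)(C)C | intermediate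
11 | ethyl 3,8-dioxo-13-nor-7-epi-eudesm-4-en-12-oate (7α arm, not isolated) | CCOC(=O)C[C@@H]1CC2=C(C)C(=O)CC[C@]2(C)CC1=O | intermediate
12 | ethyl 3,8-dioxo-13-noreudesm-4-en-12-oate (7β arm) | CCOC(=O)C[C@H]1CC2=C(C)C(=O)CC[C@]2(C)CC1=O | intermediate
13 | ethyl 8β-hydroxy-3-oxo-13-noreudesm-4-en-12-oate (not isolated) | CCOC(=O)C[C@H]1CC2=C(C)C(=O)CC[C@]2(C)C[C@H]1O | intermediate
14 | 3-oxo-13-noreudesm-4-en-12,8β-olide (cis-lactone, 7α-H, 8α-H) | O=C1C[C@H]2CC3=C(C)C(=O)CC[C@]3(C)C[C@H]2O1 | intermediate
15 | 3β-hydroxy-13-noreudesm-4-en-12,8β-olide | O=C1C[C@H]2CC3=C(C)[C@@H](O)CC[C@]3(C)C[C@H]2O1 | intermediate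
16 | 13-dimethylamino-3β-hydroxyeudesm-4-en-12,8β-olide (C11 epimers, not isolated) | O=C1C(CN(C)C)[C@H]2CC3=C(C)[C@@H](O)CC[C@]3(C)C[C@H]2O1 | intermediate
17 | N-methyl iodide of 16 (C11 epimers, not isolated) | O=C1C(C[N+](C)(C)C)[C@H]2CC3=C(C)[C@@H](O)CC[C@]3(C)C[C@H]2O1.[I-] | intermediate
18 | 3β-hydroxyeudesma-4,11(13)-dien-12,8β-olide | O=C1C(=C)[C@H]2CC3=C(C)[C@@H](O)CC[C@]3(C)C[C@H]2O1 | intermediate
19 | 3β-isobutyryloxyeudesma-4,11(13)-dien-12,8β-olide | O=C1C(=C)[C@H]2CC3=C(C)[C@@H](OC(=O)C(C)C)CC[C@]3(C)C[C@H]2O1 | intermediate
20 | lithium 8β-hydroxy-3β-isobutyryloxyeudesma-4,11(13)-dien-12-oate (not isolated) | [Li+].[O-]C(=O)C(=C)[C@H]1CC2=C(C)[C@@H](OC(=O)C(C)C)CC[C@]2(C)C[C@H]1O | intermediate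
21 | methyl 8β-hydroxy-3β-isobutyryloxyeudesma-4,11(13)-dien-12-oate | COC(=O)C(=C)[C@H]1CC2=C(C)[C@@H](OC(=O)C(C)C)CC[C@]2(C)C[C@H]1O | intermediate
22 | methyl 8β-acetoxy-3β-isobutyryloxyeudesma-4,11(13)-dien-12-oate | COC(=O)C(=C)[C@H]1CC2=C(C)[C@@H](OC(=O)C(C)C)CC[C@]2(C)C[C@H]1OC(C)=O | intermediate
23 | methyl 8β-acetoxy-5α-hydroperoxy-3β-isobutyryloxyeudesma-4(15),11(13)-dien-12-oate | C=C(C(=O)OC)[C@H]1C[C@@]2(OO)C(=C)[C@@H](OC(=O)C(C)C)CC[C@]2(C)C[C@H]1OC(C)=O | target

## Step count and least certain steps

Total: 14 steps. Longest linear sequence: 14 steps (1 to 23); 3 enters at step 2.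

**Step 2 (key step).** Three things could go wrong.
- The catalyst may bind the more basic C1 carbonyl (the vinylogous ester oxygen), which would polarise C5 instead of C10 and erode both regio- and enantioselectivity.
- The acidic catalyst may protodesilylate the diene before it adds.
- The sense of facial shielding rests on a binding model.

Fallback: 3 and 2 are combined without catalyst in warm toluene, where the C4 carbonyl alone directs C9 to C10. This gives the racemate, that is 4 together with the mirror-image adduct F1. The enantiomers are separated by preparative chromatography on a chiral stationary phase, and the route is rejoined at 4.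

**Step 5.** The acid needed for the transposition may also hydrolyse the ring-B silyl enol ether, because both groups are enol ethers and differ only in rate. That would lose the regiodefined C7=C8 position. Fallback: 7 is hydrolysed on purpose with dilute HCl in THF to the dienedione F2. Its dienone has no α′-hydrogens, so kinetic deprotonation with LiN(i-Pr)2 at −78 °C should occur at the saturated ketone on the C7 side, away from the quaternary carbon. Trapping with TBSOTf returns 8.

**Step 7.** The carbenoid may be diverted (ylide formation at the enone carbonyl, C–H insertion), and the equilibration at C7 may stop at a mixture, because the axial position is only mildly penalised with C5 and C8 both sp2. Fallback: from 9, a Lewis-acid alkylation of the silyl enol ether with ethyl chloro(phenylthio)acetate and ZnBr2 gives the α-phenylthio keto ester F3. Desulfurisation with Bu3SnH and AIBN then gives 11 and 12, and DBU equilibration gives 12.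

**Step 12 (with step 13).** The 8β-hydroxy ester may close back to the lactone before the hindered axial hydroxyl is acetylated. Hydroxide may also attack the isobutyrate or add to the acrylate. Fallback: from 20, the hydroxyl is capped before any ester exists at C12. Deprotonation with KN(SiMe3)2 and one equivalent of Ac2O at −78 °C acetylates the alkoxide and gives, after mild acidification, the acetoxy acid F4. This cannot lactonise and is methylated with trimethylsilyldiazomethane to give 22, bypassing 21.

**Step 14.** Singlet oxygen may abstract the aligned α-hydrogen on C3 instead of a C15 hydrogen, or the hydroperoxide may fragment on isolation. Fallback: from 22, the C5 oxygen is introduced as an epoxide and the alkene is moved separately. Dimethyldioxirane gives the 4α,5α-epoxide F5. Radical opening with Cp2TiCl (from Cp2TiCl2 and Mn), an ester-tolerant epoxide-to-allylic-alcohol isomerisation, should give the 5α-hydroxy-4(15)-ene F6 by hydrogen loss from C15. Acid-catalysed exchange of the tertiary allylic hydroxyl with concentrated H2O2 then gives 23, with attack expected anti to C14. This is longer and less selective at the ionisation step than the ene reaction.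

## Further compounds

F1 | step 2 | mirror-image cis adduct (ent-4) | C1[C@H]2C(=O)C(OC)=CC(=O)[C@@]2(C)CC(O[Si](C)(C)C(C)(C)C)=C1
F2 | step 5 | 11,12,13-trinoreudesma-1,4-diene-3,8-dione | O=C1CCC2=C(C)C(=O)C=C[C@]2(C)C1
F3 | step 7 | ethyl 3,8-dioxo-11-phenylthio-13-noreudesm-4-en-12-oate (C7 and C11 epimers) | CCOC(=O)C(Sc1ccccc1)C1CC2=C(C)C(=O)CC[C@]2(C)CC1=O
F4 | step 12 | 8β-acetoxy-3β-isobutyryloxyeudesma-4,11(13)-dien-12-oic acid | OC(=O)C(=C)[C@H]1CC2=C(C)[C@@H](OC(=O)C(C)C)CC[C@]2(C)C[C@H]1OC(C)=O
F5 | step 14 | methyl 8β-acetoxy-4α,5α-epoxy-3β-isobutyryloxyeudesm-11(13)-en-12-oate | C=C(C(=O)OC)[C@H]1C[C@@]2(O3)[C@@]3(C)[C@@H](OC(=O)C(C)C)CC[C@]2(C)C[C@H]1OC(C)=O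
F6 | step 14 | methyl 8β-acetoxy-5α-hydroxy-3β-isobutyryloxyeudesma-4(15),11(13)-dien-12-oate | C=C(C(=O)OC)[C@H]1C[C@@]2(O)C(=C)[C@@H](OC(=O)C(C)C)CC[C@]2(C)C[C@H]1OC(C)=O
A1 | alternative 1 | mixed bromoacetal of the 8β-hydroxy-4,6-diene 3β-isobutyrate | C1=CC2=C(C)[C@@H](OC(=O)C(C)C)CC[C@]2(C)C[C@H]1OC(CBr)OCC
A2 | alternative 1 | cis-fused lactol ethyl ether with C4=C5 alkene | CCOC1C[C@H]2CC3=C(C)[C@@H](OC(=O)C(C)C)CC[C@]3(C)C[C@H]2O1
A3 | alternative 2 | ten-membered (E)-4-en-3-one with C10=C14 methylene and 8,12-lactone | C[C@H]1[C@H]2C/C=C(\C)C(=O)CCC(=C)C[C@H]2OC1=O
A4 | alternative 2 | 3-keto eudesmane 8,12-lactone with C10 methyl | C[C@H]1[C@H]2C[C@H]3[C@H](C)C(=O)CC[C@]3(C)C[C@H]2OC1=O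
A5 | alternative 3 | bicyclo[2.2.2]octene vinyl carbinol with C4 dimethyl ketal, C8 methoxy and C7 ester | C=C[C@]1(O)C(OC)(OC)[C@H]2C[C@H](C(=O)OC)[C@]1(OC)C=C2C
A6 | alternative 3 | cis-decalin with C3 ketone, C4 dimethyl ketal, C8 methyl enol ether and C7 ester | COC(=O)[C@H]1C[C@@H]2C(OC)(OC)C(=O)CC[C@]2(C)C=C1OC
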